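**Strategy.** The cis-fused hydroazulene is made from a drimane-type trans-decalin by one cationic 1,2-alkyl shift. In ring B of the precursor, an 11-nordrimane with an equatorial 9β-hydroxyl flanked by quaternary C8 (β-methyl, α-2-pivaloyloxyethyl arm) and quaternary C10, the C9–O bond is antiperiplanar to the C5–C10 ring-fusion bond. On triflation C5 moves from C10 to C9, contracting ring B to the cyclopentane, expanding ring A to the cycloheptane, setting the cis fusion and leaving the C10=C20 methylene. The decalin comes from (+)-sclareolide by excision of C11/C12 and enolate alkylation at C8; afterwards the arm becomes an aldehyde whose chiral hydrazone adds to 2(5H)-furanone to set C14 and C13.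

Key step: step 9

Assumption: positions are numbered biogenetically (decalin C1–C10 with C20 on C10 and C17 on C8; side chain C11–C16; "11-nordrimane" is this decalin without C11), and ketone 9 is carried as its C8 epimer mixture because step 6 erases that centre.

Step 1
Reactants: 1 (+)-sclareolide
Product: 2 sclareolide lactol (C12 hemiacetal; anomer mixture)
Conditions: i-Bu2AlH, CH2Cl2, −78 °C
Reagents that add atoms: none
Why: Lactone-to-lactol half-reduction: at −78 °C the aluminium hemiacetal is stable and gives the lactol on work-up, with no stereocentre touched.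

Step 2
Reactants: 2 sclareolide lactol
Product: 4 11-iododriman-8α-yl formate (9β-iodomethyl; 8β-methyl), via lactol hypoiodite 3 (not isolated)
Conditions: PhI(OAc)2, I2, CH2Cl2, visible light, rt
Reagents that add atoms: iodine, [I][I]
Why: Suárez hypoiodite fragmentation: the O–I bond of 3 homolyses, the anomeric alkoxy radical cleaves C11–C12 by β-scission (C12 stays as the formate on the C8 oxygen) and the primary C11 radical is capped by iodine, so C12 is excised without change at C8 or C9.

Step 3
Reactants: 4 11-iododriman-8α-yl formate
Product: 5 drim-9(11)-en-8α-yl formate (exocyclic C9=C11)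
Conditions: AgF, pyridine, rt
Reagents that add atoms: none
Why: Silver-assisted dehydroiodination (E2-type) of the hindered primary iodide removes H9, the only β-hydrogen, and gives the exocyclic alkene.

Step 4
Reactants: 5 drim-9(11)-en-8α-yl formate
Product: 7 8α-formyloxy-11-nordriman-9-one, via secondary ozonide 6 (not isolated)
Conditions: O3, CH2Cl2, −78 °C; then Me2S, −78 °C → rt
Reagents that add atoms: ozone, [O-][O+]=O
Why: Ozonolysis with reductive work-up cuts the 1,1-disubstituted alkene, C11 leaving as formaldehyde, and the tertiary formate and the saturated skeleton are inert.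

Step 5
Reactants: 7 8α-formyloxy-11-nordriman-9-one
Product: 9 11-nordriman-9-one (8-methyl ketone; C8 epimers), via diiodosamarium enolate 8 (not isolated)
Conditions: SmI2, THF/MeOH, −78 °C
Reagents that add atoms: none
Why: SmI2 reduction of an α-acyloxy ketone: electron transfer to the C9 carbonyl and β-elimination of formate give enolate 8, which methanol protonates at C8.

Step 6
Reactants: 9 11-nordriman-9-one; 10 ethyl bromoacetate
Product: 12 ethyl (8β-methyl-9-oxo-11-nordriman-8α-yl)acetate, via lithium enolate 11 (not isolated)
Conditions: LiN(i-Pr)2, THF, −78 → 0 °C; then DMPU, 10, −78 °C → rt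
Reagents that add atoms: none
Why: Enolate alkylation of the only possible enolate (C10 is quaternary) with a reactive α-halo ester; the electrophile should reach C8 from the α face, anti to the axial C10 methyl that screens the β face in a 1,3 sense, so the arm ends α (equatorial) and the methyl β (axial).

Step 7
Reactants: 12 ethyl (8β-methyl-9-oxo-11-nordriman-8α-yl)acetate
Product: 13 8α-(2-hydroxyethyl)-11-nordriman-9β-ol
Conditions: LiAlH4, THF, 0 °C → reflux
Reagents that add atoms: none
Why: Hydride reduction of ester and ketone in one operation; under steric approach control hydride should reach C9 along the axial α trajectory, away from the two β-axial methyls on C8 and C10, giving the equatorial 9β-alcohol.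

Step 8
Reactants: 13 8α-(2-hydroxyethyl)-11-nordriman-9β-ol; 14 pivaloyl chloride
Product: 15 8α-(2-pivaloyloxyethyl)-11-nordriman-9β-ol
Conditions: pyridine, CH2Cl2, 0 °C
Reagents that add atoms: none
Why: Selective acylation of the primary hydroxyl (the C9 hydroxyl lies between two quaternary carbons); an ester is preferred to an ether or silyl ether because in step 9 its oxygen cannot close an oxolane on C9 and it withdraws electron density from C8.

Step 9
Reactants: 15 8α-(2-pivaloyloxyethyl)-11-nordriman-9β-ol
Product: 18 cis-hydroazulene pivalate (C10 methylene; 8β-methyl; 8α-arm; H5 and H9 cis), via C9 triflate 16 (not isolated), via C10 carbocation 17 (not isolated)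
Conditions: Tf2O, 2,6-di-tert-butyl-4-methylpyridine, CH2Cl2, −78 → 0 °C
Reagents that add atoms: none
Why: Wagner–Meerwein 1,2-alkyl shift, closest in type to the solvolytic rearrangement of trans-decalyl sulfonates with an equatorial leaving group to hydroazulenes: triflation gives 16, whose equatorial C9–O bond is antiperiplanar to the C5–C10 bond of chair ring B, so ionisation is assisted by migration of C5 to the rear of C9, and the tertiary C10 cation 17 loses a C20 proton to the hindered pyridine or the paired triflate. The five-membered ring (C5, C6, C7, C8, C9) closes by contraction of ring B through the new C5–C9 bond, and the seven-membered ring (C10, C1, C2, C3, C4, C5, C9) arises by expansion of ring A in the same shift. The new C9 stereocentre is set by inversion (C5 enters anti to the departing oxygen while the axial H9 stays on the α face) and C5 migrates with retention, which places H9 and H5 cis. The step needs C5 and not C7 to migrate, although both ring bonds are antiperiplanar and either shift would leave a tertiary cation: the tertiary, more electron-rich C5 is the better migrating carbon, its shift relieves the congestion around C4, C10 and the diaxial 8β/10β methyl pair, and the acyloxyethyl arm disfavours charge at C8. The proton must leave from C20 and not from C1 or C9: the methyl protons are the most accessible to the hindered base at low temperature, and H9 lies on the face remote from the departing triflate. C8 and C10 are quaternary, so neither a hydride shift nor a direct E2 elimination can compete.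

Step 10
Reactants: 18 cis-hydroazulene pivalate
Product: 19 primary alcohol (8α-(2-hydroxyethyl) hydroazulene)
Conditions: i-Bu2AlH, CH2Cl2, −78 °C
Reagents that add atoms: none
Why: Reductive ester cleavage frees the primary alcohol without acid or strong base, so the exocyclic alkene stays in place.

Step 11
Reactants: 19 primary alcohol
Product: 20 aldehyde (C8–CH2–CHO)
Conditions: Dess–Martin periodinane, NaHCO3, CH2Cl2, 0 °C → rt
Reagents that add atoms: none
Why: Dess–Martin oxidation under buffered conditions stops at the aldehyde; the α-carbon is a methylene next to quaternary C8, so nothing can epimerise.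

Step 12
Reactants: 20 aldehyde; 21 (S)-1-amino-2-(methoxymethyl)pyrrolidine (SAMP)
Product: 22 (E)-SAMP hydrazone of 20
Conditions: CH2Cl2, 4 Å molecular sieves, rt
Reagents that add atoms: none
Why: Hydrazone condensation installs the chiral auxiliary that will control C14 and gives the E isomer for steric reasons.

Step 13
Reactants: 22 (E)-SAMP hydrazone; 23 2(5H)-furanone
Product: 26 hydrazone lactone (13R,14R), via lithium azaenolate 24 (not isolated), via lithium lactone enolate 25 (not isolated)
Conditions: LiN(i-Pr)2, THF, 0 °C; then 23, −78 °C; AcOH, −78 °C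
Reagents that add atoms: none
Why: SAMP-hydrazone method, azaenolate Michael addition to an α,β-unsaturated lactone: the E(C=C) azaenolate 24, with lithium chelated by the methoxymethyl arm, should be attacked on the Re face of C14 (the face used in alkylations with this auxiliary), and C13 should be set on its Si face through a compact lithium-bridged transition state in which the azaenolate nitrogen lies on the carbonyl side (over C12) and the bulky hydroazulenyl group points away from the ring (unlike topicity).

Step 14
Reactants: 26 hydrazone lactone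
Product: 27 aldehyde lactone (13R,14R)
Conditions: CuCl2, THF/H2O (pH 7 phosphate buffer), rt
Reagents that add atoms: water, O
Why: Metal-salt-promoted hydrazone hydrolysis at neutral pH returns the aldehyde without acid or oxidant, so the alkene, the lactone and the hindered C14 centre are preserved.

Step 15
Reactants: 27 aldehyde lactone
Product: 28 hydroxy lactone (13R,14R)
Conditions: NaBH4, MeOH, 0 °C
Reagents that add atoms: none
Why: Chemoselective borohydride reduction: the aldehyde is reduced at 0 °C while the γ-lactone and the alkene are untouched.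

Step 16
Reactants: 28 hydroxy lactone; 29 acetic anhydride
Product: 30 target CNP0235949.1
Conditions: pyridine, DMAP (cat.), CH2Cl2, 0 °C → rt
Reagents that add atoms: none
Why: Acetylation with nucleophilic catalysis caps the primary alcohol before it can transesterify the lactone and gives the target.

**Compound list**

1 | (+)-sclareolide | CC1(C)CCC[C@@]2(C)[C@H]1CC[C@@]1(C)OC(=O)C[C@H]21 | starting material
2 | sclareolide lactol (C12 hemiacetal, anomer mixture) | CC1(C)CCC[C@@]2(C)[C@H]1CC[C@@]1(C)OC(O)C[C@H]21 | intermediate
3 | lactol hypoiodite | CC1(C)CCC[C@@]2(C)[C@H]1CC[C@@]1(C)OC(OI)C[C@H]21 | intermediate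
4 | 11-iododriman-8α-yl formate (trans-decalin, 9β-CH2I, 8β-CH3, 8α-OCHO) | CC1(C)CCC[C@@]2(C)[C@H]1CC[C@@](C)(OC=O)[C@@H]2CI | intermediate
5 | drim-9(11)-en-8α-yl formate | CC1(C)CCC[C@@]2(C)[C@H]1CC[C@@](C)(OC=O)C2=C | intermediate
6 | secondary ozonide of 5 (spiro-1,2,4-trioxolane at C9) | CC1(C)CCC[C@@]2(C)[C@H]1CC[C@@](C)(OC=O)C21OCOO1 | intermediate
7 | 8α-formyloxy-11-nordriman-9-one | CC1(C)CCC[C@@]2(C)[C@H]1CC[C@@](C)(OC=O)C2=O | intermediate
8 | diiodosamarium enolate (C8=C9) | CC1(C)CCC[C@@]2(C)[C@H]1CCC(C)=C2O[Sm](I)I | intermediate
9 | 11-nordriman-9-one (8-methyl ketone; drawn as the equatorial 8α-methyl epimer) | CC1(C)CCC[C@@]2(C)[C@H]1CC[C@@H](C)C2=O | intermediate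
10 | ethyl bromoacetate | CCOC(=O)CBr | starting material
11 | lithium enolate of 9 (C8=C9) | CC1(C)CCC[C@@]2(C)[C@H]1CCC(C)=C2[O-].[Li+] | intermediate
12 | ethyl (8β-methyl-9-oxo-11-nordriman-8α-yl)acetate | CC1(C)CCC[C@@]2(C)[C@H]1CC[C@@](C)(CC(=O)OCC)C2=O | intermediate
13 | 8α-(2-hydroxyethyl)-11-nordriman-9β-ol (equatorial 9-OH) | CC1(C)CCC[C@@]2(C)[C@H]1CC[C@@](C)(CCO)[C@@H]2O | intermediate
14 | pivaloyl chloride | CC(C)(C)C(Cl)=O | starting material
15 | 8α-(2-pivaloyloxyethyl)-11-nordriman-9β-ol (key-step precursor) | CC1(C)CCC[C@@]2(C)[C@H]1CC[C@@](C)(CCOC(=O)C(C)(C)C)[C@@H]2O | intermediate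
16 | C9 triflate of 15 | CC1(C)CCC[C@@]2(C)[C@H]1CC[C@@](C)(CCOC(=O)C(C)(C)C)[C@@H]2OS(=O)(=O)C(F)(F)F | intermediate
17 | tertiary C10 carbocation of the cis-hydroazulene (triflate ion pair) | C[C+]1CCCC(C)(C)[C@@H]2CC[C@@](C)(CCOC(=O)C(C)(C)C)[C@H]12.[O-]S(=O)(=O)C(F)(F)F | intermediate
18 | cis-hydroazulene pivalate (C10=C20 methylene, 4,4-dimethyl, 8β-methyl, 8α-(2-pivaloyloxyethyl), H5 and H9 cis to each other and to the arm) | C=C1CCCC(C)(C)[C@@H]2CC[C@@](C)(CCOC(=O)C(C)(C)C)[C@H]12 | intermediate
19 | primary alcohol (arm = CH2CH2OH) | C=C1CCCC(C)(C)[C@@H]2CC[C@@](C)(CCO)[C@H]12 | intermediate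
20 | aldehyde (arm = CH2CHO) | C=C1CCCC(C)(C)[C@@H]2CC[C@@](C)(CC=O)[C@H]12 | intermediate
21 | (S)-1-amino-2-(methoxymethyl)pyrrolidine (SAMP) | COC[C@@H]1CCCN1N | starting material
22 | (E)-SAMP hydrazone of 20 | C=C1CCCC(C)(C)[C@@H]2CC[C@@](C)(C/C=N/N3CCC[C@H]3COC)[C@H]12 | intermediate
23 | 2(5H)-furanone | O=C1OCC=C1 | starting material
24 | lithium azaenolate of 22 (E about C14=C15) | C=C1CCCC(C)(C)[C@@H]2CC[C@@](C)(/C=C/[N-]N3CCC[C@H]3COC)[C@H]12.[Li+] | intermediate
25 | lithium enolate of lactone 26 (C11=C12) | C=C1CCCC(C)(C)[C@@H]2CC[C@@](C)([C@H](/C=N/N3CCC[C@H]3COC)[C@@H]3COC([O-])=C3)[C@H]12.[Li+] | intermediate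
26 | hydrazone lactone (13R,14R): C14 bears the CH=N–N hydrazone carbon and the lactone β-carbon C13 | C=C1CCCC(C)(C)[C@@H]2CC[C@@](C)([C@H](/C=N/N3CCC[C@H]3COC)[C@@H]3COC(=O)C3)[C@H]12 | intermediate
27 | aldehyde lactone (13R,14R) | C=C1CCCC(C)(C)[C@@H]2CC[C@@](C)([C@H](C=O)[C@@H]3COC(=O)C3)[C@H]12 | intermediate
28 | hydroxy lactone (13R,14R) | C=C1CCCC(C)(C)[C@@H]2CC[C@@](C)([C@H](CO)[C@@H]3COC(=O)C3)[C@H]12 | intermediate
29 | acetic anhydride | CC(=O)OC(C)=O | starting material
30 | CNP0235949.1 | C=C1CCCC(C)(C)[C@@H]2CC[C@@](C)([C@H](COC(C)=O)[C@@H]3COC(=O)C3)[C@H]12 | target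

**Step count and risks**

Total steps: 16, all in one line. Longest linear sequence: 16 steps from (+)-sclareolide 1.

Steps most likely to fail:

1. Step 9. The C10 cation may lose a ring proton (from C1, less likely from C9) instead of a methyl proton, and a shift of C7 may compete with that of C5. Fallback (addresses the proton loss): setting out from 15, the rearrangement is run as in step 9 and the whole olefin fraction, that is 18 together with its C1(10) double-bond isomer F1, is hydrochlorinated (dry HCl, CH2Cl2, −78 °C). Markovnikov addition converges both alkenes on the C10 tertiary chloride F2. Bulky-base E2 elimination (KOC(CH3)3, THF, 0 °C → rt) should then take a methyl proton by preference (Hofmann orientation) and comes back to the route at 18.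

2. Step 13. The face of the furanone is chosen only by the transition-state geometry, so selectivity at C13 may be low or reversed; proton transfer from C16 of the furanone to the azaenolate may also compete with addition. Fallback: setting out from 22, the azaenolate is added instead to (5S)-5-[(1S,2R,5S)-menthyloxy]-2(5H)-furanone F3, made by acid-catalysed acetalisation of 5-hydroxy-2(5H)-furanone with (+)-menthol and crystallisation of the (5S) epimer. Its alkoxy group on C16 covers one face, so C14 must bond to C13 anti to it; C13 is then fixed by the acceptor and C14 by the auxiliary, giving acetal adduct F4. CuCl2 hydrolysis as in step 14 gives aldehyde acetal F5. NaBH4 in MeOH, then aqueous KOH/NaBH4 (opening of the pseudo-ester, loss of menthol, reduction of the freed C16 aldehyde) and acidification to pH 3 close the γ-lactone and come back to the route at 28.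

3. Step 6. Attack on the β face of the enolate would give the wrong C8 epimer, and the hindered tetrasubstituted enolate may O-alkylate. Fallback: setting out from 9, KN(SiMe3)2 and allyl chloroformate give allyl enol carbonate F6. Decarboxylative Tsuji allylation (Pd2(dba)3 as zerovalent palladium source, t-Bu-PHOX ligand in the antipode that reinforces α-face delivery, THF) gives the 8α-allyl ketone F7 under catalyst control. Ozonolysis (O3; Me2S) cuts the allyl group to keto aldehyde F8, and LiAlH4 reduces both carbonyl groups, coming back to the route at 13.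

Further compounds
F1 | step 9 | C1(10)-ene isomer of 18 (endocyclic alkene, methyl on C10) | CC1=CCCC(C)(C)[C@@H]2CC[C@@](C)(CCOC(=O)C(C)(C)C)[C@H]12
F2 | step 9 | C10 tertiary chloride of the cis-hydroazulene pivalate | CC1(Cl)CCCC(C)(C)[C@@H]2CC[C@@](C)(CCOC(=O)C(C)(C)C)[C@H]12
F3 | step 13 | (5S)-5-[(1S,2R,5S)-menthyloxy]-2(5H)-furanone | O=C1C=C[C@@H](O[C@H]2C[C@@H](C)CC[C@@H]2C(C)C)O1
F4 | step 13 | acetal adduct: SAMP hydrazone with 5-menthyloxy lactone (C14 anti to the menthyloxy group) | C=C1CCCC(C)(C)[C@@H]2CC[C@@](C)([C@H](/C=N/N3CCC[C@H]3COC)[C@H]3CC(=O)O[C@@H]3O[C@H]3C[C@@H](C)CC[C@@H]3C(C)C)[C@H]12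
F5 | step 13 | aldehyde acetal (C15 aldehyde, 5-menthyloxy lactone) | C=C1CCCC(C)(C)[C@@H]2CC[C@@](C)([C@H](C=O)[C@H]3CC(=O)O[C@@H]3O[C@H]3C[C@@H](C)CC[C@@H]3C(C)C)[C@H]12
F6 | step 6 | allyl enol carbonate of 9 | CC1(C)CCC[C@@]2(C)[C@H]1CCC(C)=C2OC(=O)OCC=C
F7 | step 6 | 8α-allyl-8β-methyl-11-nordriman-9-one | CC1(C)CCC[C@@]2(C)[C@H]1CC[C@@](C)(CC=C)C2=O
F8 | step 6 | (8β-methyl-9-oxo-11-nordriman-8α-yl)acetaldehyde | CC1(C)CCC[C@@]2(C)[C@H]1CC[C@@](C)(CC=O)C2=O
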